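**Strategy.** The plan rests on cutting C4a''–C5'', so that resorcinol ring D is grown last onto a finished 4-pyranone (ring E). It exploits the fact that rings D and E share the C4a''–C8a'' bond while ring B sits on C8'', next to the O1''-bearing C8a''. The ring oxygen is already on C8a'' when ring D is made, so the aryl group cannot end up at C6''. The congested C5'–C8'' linkage is forged while C8'' is still an sp3 benzylic carbon. One heating step turns a tert-butyl β-keto ester into a dienylketene that ring-closes and aromatises to the 5'',7''-dihydroxyflavone. The precursor is a racemic tert-butyl 3-oxobutanoate carrying ring B and a 6-aryl-4-pyranon-2-yl group on C4. C2 is set afterwards by enantioselective conjugate arylation.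

Key step: step 10

Numbering: unprimed atoms are flavanone rings A and C, primed atoms ring B, double-primed atoms flavone rings D (carbocycle) and E (pyranone), and triple-primed atoms ring F (4-hydroxyphenyl).

Assumption (sense of induction): the (S)-pyridine-oxazoline ligand is known to give (R)-3-aryl-3-methylcyclohexanones, and the same facial delivery to a chromone corresponds to (2R). The (R)-ligand is therefore specified for the (2S) target, and the antipode is used if a phenylboronic acid test shows the opposite sense.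

Assumption (biaryl axis): the C5'–C8'' axis has three ortho substituents and is taken to rotate freely enough, as in related 3',8''-biflavones, not to count as a stereoelement. This matches the target SMILES.

**Step 1**
Reactants: 1 5-bromo-2-hydroxy-3-methoxybenzaldehyde
Product: 2 5-bromo-2,3-dihydroxybenzaldehyde
Conditions: BBr3 (2.5 equiv), CH2Cl2, −78 °C to rt; then H2O
Reagents that add atoms: none
Why: Lewis-acid cleavage of an aryl methyl ether (BBr3 demethylation) is routine for o-vanillin derivatives and removes the one ether that the final hydrogenolysis could not take off.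

**Step 2**
Reactants: 2 5-bromo-2,3-dihydroxybenzaldehyde
Product: 3 2,3-bis(benzyloxy)-5-bromobenzaldehyde
Conditions: BnBr (2.4 equiv), K2CO3, DMF, 60 °C
Reagents that add atoms: benzyl bromide, BrCc1ccccc1
Why: Williamson etherification of both phenols installs benzyl groups that survive strong base, acid, 144 °C and palladium coupling and all leave together in the last step.

**Step 3**
Reactants: 3 2,3-bis(benzyloxy)-5-bromobenzaldehyde
Product: 4 1-[2,3-bis(benzyloxy)-5-bromophenyl]-2-(methylsulfinyl)-2-(methylsulfanyl)ethene (alkene isomers, racemic at sulfur)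
Conditions: CH3S(O)CH2SCH3, benzyltrimethylammonium hydroxide (cat., 40% in MeOH), THF, reflux
Reagents that add atoms: methyl (methylsulfinyl)methyl sulfide, CSCS(C)=O
Why: Base-catalysed Knoevenagel-type condensation of the acidic CH2 of the dithioacetal S-oxide with a non-enolisable aromatic aldehyde gives a ketene dithioacetal S-oxide, a masked arylacetic acid whose alkene geometry and sulfur stereocentre are both erased in step 4.

**Step 4**
Reactants: 4 the ketene dithioacetal S-oxide
Product: 5 methyl [2,3-bis(benzyloxy)-5-bromophenyl]acetate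
Conditions: HCl (3 M in MeOH), 0 °C to 40 °C
Reagents that add atoms: methanol, CO
Why: Acid alcoholysis of a ketene dithioacetal S-oxide (protonation at the benzylic carbon, addition of methanol, Pummerer-type loss of both sulfur groups as the disulfide) gives the one-carbon homologated arylacetate under conditions mild enough for aryl benzyl ethers.

**Step 5**
Reactants: 6 4-benzyloxyacetophenone
Product: 7 1-[4-(benzyloxy)phenyl]butane-1,3-dione
Conditions: NaH (2.5 equiv), EtOAc (5 equiv), THF, reflux; then aq HCl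
Reagents that add atoms: ethyl acetate, CCOC(C)=O
Why: Crossed Claisen condensation of a methyl ketone enolate with ethyl acetate is driven by formation of the stable sodium diketonate.

**Step 6**
Reactants: 7 1-[4-(benzyloxy)phenyl]butane-1,3-dione (2.5 equiv); 5 methyl [2,3-bis(benzyloxy)-5-bromophenyl]acetate
Product: 9 1-[4-(benzyloxy)phenyl]-6-[2,3-bis(benzyloxy)-5-bromophenyl]hexane-1,3,5-trione, via dilithio dianion 8 (not isolated)
Conditions: 7, LiN(iPr)2 (2 equiv per 7), THF, −78 to 0 °C; then 5, −78 to 0 °C; AcOH quench at −20 °C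
Reagents that add atoms: LiN(iPr)2, [Li+].CC(C)[N-]C(C)C (lithium of intermediate 8 only)
Why: Claisen-type γ-acylation of a 1,3-diketone dianion by an ester occurs at the terminal, more basic carbanion, the cheap dianion being used in excess so that it also absorbs the acidic protons of 9 and any proton transfer from the arylacetate, while the cold acidic quench avoids base-induced aldol closure of C6 onto C1.

**Step 7**
Reactants: 9 the 1,3,5-triketone
Product: 10 2-{[2,3-bis(benzyloxy)-5-bromophenyl]methyl}-6-[4-(benzyloxy)phenyl]-4H-pyran-4-one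
Conditions: CF3CO2H, CH2Cl2, rt
Reagents that add atoms: none
Why: Acid-catalysed cyclodehydration of a 1,3,5-triketone gives the 4-pyranone, and only one pyranone is possible because either terminal carbonyl oxygen can become the ring oxygen with the same result.

**Step 8**
Reactants: 10 the 2-benzyl-4-pyranone
Product: 12 racemic 2-[2,3-bis(benzyloxy)-5-bromophenyl]-2-{6-[4-(benzyloxy)phenyl]-4-oxo-4H-pyran-2-yl}acetic acid, via lithium dienolate 11 (not isolated)
Conditions: LiN(SiMe3)2 (2.2 equiv), THF, −78 °C; dry CO2, −78 to −20 °C; cold 1 M HCl to pH 3; used without heating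
Reagents that add atoms: carbon dioxide, O=C=O; LiN(SiMe3)2, [Li+].C[Si](C)(C)[N-][Si](C)(C)C (lithium of intermediate 11 only)
Why: This is lateral (vinylogous) deprotonation of a 2-alkyl-4-pyranone followed by carboxylation, in which the CH2 between ring B and the pyranone is by far the most acidic site, the silylamide leaves the aryl bromide alone, attack of CO2 at the exocyclic carbon restores the pyranone, any double carboxylation corrects itself on acidification, and the new C8'' centre is racemic and is erased in step 10.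

**Step 9**
Reactants: 12 the aryl(pyranonyl)acetic acid; 13 mono-tert-butyl malonate
Product: 15 racemic tert-butyl 4-[2,3-bis(benzyloxy)-5-bromophenyl]-4-{6-[4-(benzyloxy)phenyl]-4-oxo-4H-pyran-2-yl}-3-oxobutanoate, via acyl imidazolide 14 (not isolated)
Conditions: 12, 1,1'-carbonyldiimidazole, THF, 0 °C to rt; added to 13 (2 equiv), MgCl2, Et3N, MeCN, rt; aq citric acid
Reagents that add atoms: 1,1'-carbonyldiimidazole, O=C(n1ccnc1)n1ccnc1 (imidazolyl group of intermediate 14 only; nothing from it remains in 15)
Why: In this Masamune–Brooks decarboxylative Claisen homologation the neutral magnesium malonate attacks the acyl imidazolide under conditions that tolerate a very acidic α-hydrogen, whereas direct acylation of 11 by an activated malonate half-ester would end in proton transfer from the malonyl CH2.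

**Step 10**
Reactants: 15 the tert-butyl β-keto ester
Product: 19 8-[2,3-bis(benzyloxy)-5-bromophenyl]-2-[4-(benzyloxy)phenyl]-5,7-dihydroxy-4H-chromen-4-one, via acylketene 16 (not isolated), via dienylketene 17 (not isolated), via cyclohexadienone 18 (not isolated)
Conditions: o-xylene, reflux (144 °C), N2 sweep to carry off t-BuOH, base-washed glassware, syringe-pump addition of 15 over 8 h to a final 2 mM, then 1 h
Reagents that add atoms: none
Why: Proposed new method: above about 110 °C the chelated enol of 15 expels tert-butanol through a six-membered transition state to give acylketene 16, and a proton shift from the doubly activated C8'' to the C7'' oxygen converts it into dienylketene 17, whose three π bonds are C5''=C6'' of the ketene, C7''=C8'' of the enol and C8a''=C4a'' of ring E. Ring D closes by thermal disrotatory 6π electrocyclisation (equally describable as six-membered C-acylation of the enol-ether-like C4a'' by the ketene carbon), forming C4a''–C5'' and giving cyclohexadienone 18, which tautomerises irreversibly to the resorcinol with its 5''-OH chelated to the C4'' carbonyl. The closest known reaction types are dienylketene benzannulations (Danheiser benzannulation and cyclobutenone ring-opening variants, also with heteroaromatic π bonds as terminus) and acylketene release from tert-butyl β-keto esters in transacetoacetylation, but a 4-pyranone C=C as triene terminus has not been shown. No stereocentre is created, since the racemic C8'' centre of 15 becomes sp2 and the transient C4a'' centre of 18 is lost on aromatisation. The step needs capture at C4a'' rather than closure onto C6' of ring B, oxygen addition or ketene dimerisation: the pyranone bond is far less aromatic and more nucleophilic than the bromine-flanked benzene position, the two enol geometries interconvert through the keto form so that the productive one is continuously replenished, adducts of tert-butanol or of product phenols are β-keto esters that revert to 16 at this temperature, and slow addition at high dilution holds back dimerisation. Regiochemistry is not in question because C8a'' already carries O1'', so ring B can only sit on C8''.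

**Step 11**
Reactants: 19 the 5,7-dihydroxy-8-arylflavone
Product: 20 5,7-bis(benzyloxy)-8-[2,3-bis(benzyloxy)-5-bromophenyl]-2-[4-(benzyloxy)phenyl]-4H-chromen-4-one
Conditions: BnBr (3 equiv), K2CO3 (4 equiv), DMF, 80 °C
Reagents that add atoms: benzyl bromide, BrCc1ccccc1
Why: Williamson etherification, pushed by heat and excess reagent so that the chelated 5''-OH and the hindered 7''-OH both react, masks the phenols for the two palladium steps.

**Step 12**
Reactants: 20 the pentabenzyl bromoflavone
Product: 21 5,7-bis(benzyloxy)-8-[2,3-bis(benzyloxy)-5-(4,4,5,5-tetramethyl-1,3,2-dioxaborolan-2-yl)phenyl]-2-[4-(benzyloxy)phenyl]-4H-chromen-4-one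
Conditions: B2pin2 (1.5 equiv), PdCl2(dppf) (5 mol%), KOAc (3 equiv), 1,4-dioxane, 90 °C
Reagents that add atoms: bis(pinacolato)diboron, CC1(C)OB(OC1(C)C)B1OC(C)(C)C(C)(C)O1
Why: Miyaura borylation of an aryl bromide with hydrogen on both ortho positions is unhindered, and KOAc is too weak a base to harm the flavone.

**Step 13**
Reactants: 21 the pinacol boronate
Product: 22 {3,4-bis(benzyloxy)-5-[5,7-bis(benzyloxy)-2-(4-benzyloxyphenyl)-4-oxo-4H-chromen-8-yl]phenyl}boronic acid
Conditions: NaIO4 (3 equiv), NH4OAc (3 equiv), THF/acetone/H2O, rt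
Reagents that add atoms: water, O
Why: Oxidative cleavage of the pinacol unit with periodate frees the boronic acid, which is needed because pinacol esters transmetalate too slowly to the cationic palladium catalyst of step 15.

**Step 14**
Reactants: 23 5,7-dihydroxychromone
Product: 24 5,7-bis(benzyloxy)-4H-chromen-4-one
Conditions: BnBr (3 equiv), K2CO3, DMF, 80 °C
Reagents that add atoms: benzyl bromide, BrCc1ccccc1
Why: Williamson etherification under anhydrous carbonate conditions protects both phenols, including the chelated 5-OH, without opening the base-sensitive unsubstituted pyranone ring.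

**Step 15**
Reactants: 22 the boronic acid; 24 5,7-bis(benzyloxy)-4H-chromen-4-one (2 equiv)
Product: 25 (2S)-5,7-bis(benzyloxy)-2-{3,4-bis(benzyloxy)-5-[5,7-bis(benzyloxy)-2-(4-benzyloxyphenyl)-4-oxo-4H-chromen-8-yl]phenyl}-2,3-dihydro-4H-chromen-4-one
Conditions: Pd(OCOCF3)2 (10 mol%), (R)-4-tert-butyl-2-(pyridin-2-yl)-4,5-dihydrooxazole (12 mol%), NH4PF6 (30 mol%), H2O (5 equiv), ClCH2CH2Cl, 60 °C
Reagents that add atoms: none
Why: In this enantioselective conjugate addition of an arylboronic acid to a chromone, catalysed by cationic divalent palladium bearing a pyridine-oxazoline (transmetalation, insertion of C2=C3 into the aryl–palladium bond, protonolysis of the palladium enolate), the tert-butyl group of the (R)-ligand steers the aryl group to the Re face of C2 and so sets (2S), while the 2-aryl-substituted, crowded ring E of the boronic acid is too hindered to compete as acceptor.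

**Step 16**
Reactants: 25 the heptabenzyl ether
Product: 26 (2S)-2-{3,4-dihydroxy-5-[5,7-dihydroxy-2-(4-hydroxyphenyl)-4-oxo-4H-chromen-8-yl]phenyl}-5,7-dihydroxy-2,3-dihydro-4H-chromen-4-one (CNP0204144.1)
Conditions: H2 (1 atm), Pd/C (10 wt% Pd), THF/MeOH 1:1, rt; neutral work-up without heating
Reagents that add atoms: none
Why: Catalytic hydrogenolysis removes all seven benzyl ethers under neutral conditions, which matters because the free 4'-hydroxyflavanone racemises in base through ring-opening to the chalcone, and the C2''=C3'' bond and the C4 ketone should not be reduced at 1 atm and room temperature.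

**Compound list**

1 | 5-bromo-2-hydroxy-3-methoxybenzaldehyde | COc1cc(Br)cc(C=O)c1O | starting material
2 | 5-bromo-2,3-dihydroxybenzaldehyde | O=Cc1cc(Br)cc(O)c1O | intermediate
3 | 2,3-bis(benzyloxy)-5-bromobenzaldehyde | O=Cc1cc(Br)cc(OCc2ccccc2)c1OCc1ccccc1 | intermediate
4 | 1-[2,3-bis(benzyloxy)-5-bromophenyl]-2-(methylsulfinyl)-2-(methylsulfanyl)ethene (alkene isomers, racemic at sulfur) | CSC(=Cc1cc(Br)cc(OCc2ccccc2)c1OCc1ccccc1)S(C)=O | intermediate
5 | methyl [2,3-bis(benzyloxy)-5-bromophenyl]acetate | COC(=O)Cc1cc(Br)cc(OCc2ccccc2)c1OCc1ccccc1 | intermediate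
6 | 4-benzyloxyacetophenone | CC(=O)c1ccc(OCc2ccccc2)cc1 | starting material
7 | 1-[4-(benzyloxy)phenyl]butane-1,3-dione | CC(=O)CC(=O)c1ccc(OCc2ccccc2)cc1 | intermediate
8 | dilithio dianion of 7 (bis-enolate) | [Li+].[Li+].C=C([O-])C=C([O-])c1ccc(OCc2ccccc2)cc1 | intermediate
9 | 1-[4-(benzyloxy)phenyl]-6-[2,3-bis(benzyloxy)-5-bromophenyl]hexane-1,3,5-trione | O=C(CC(=O)CC(=O)c1ccc(OCc2ccccc2)cc1)Cc1cc(Br)cc(OCc2ccccc2)c1OCc1ccccc1 | intermediate
10 | 2-{[2,3-bis(benzyloxy)-5-bromophenyl]methyl}-6-[4-(benzyloxy)phenyl]-4H-pyran-4-one | O=c1cc(Cc2cc(Br)cc(OCc3ccccc3)c2OCc2ccccc2)oc(-c2ccc(OCc3ccccc3)cc2)c1 | intermediate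
11 | lithium dienolate of 10 (2-benzylidene-2H-pyran-4-olate) | [Li+].[O-]C1=CC(=Cc2cc(Br)cc(OCc3ccccc3)c2OCc2ccccc2)OC(c2ccc(OCc3ccccc3)cc2)=C1 | intermediate
12 | racemic 2-[2,3-bis(benzyloxy)-5-bromophenyl]-2-{6-[4-(benzyloxy)phenyl]-4-oxo-4H-pyran-2-yl}acetic acid | OC(=O)C(c1cc(Br)cc(OCc2ccccc2)c1OCc1ccccc1)c1cc(=O)cc(-c2ccc(OCc3ccccc3)cc2)o1 | intermediate
13 | mono-tert-butyl malonate | CC(C)(C)OC(=O)CC(=O)O | starting material
14 | racemic acyl imidazolide of 12 | O=C(C(c1cc(Br)cc(OCc2ccccc2)c1OCc1ccccc1)c1cc(=O)cc(-c2ccc(OCc3ccccc3)cc2)o1)n1ccnc1 | intermediate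
15 | racemic tert-butyl 4-[2,3-bis(benzyloxy)-5-bromophenyl]-4-{6-[4-(benzyloxy)phenyl]-4-oxo-4H-pyran-2-yl}-3-oxobutanoate | CC(C)(C)OC(=O)CC(=O)C(c1cc(Br)cc(OCc2ccccc2)c1OCc1ccccc1)c1cc(=O)cc(-c2ccc(OCc3ccccc3)cc2)o1 | intermediate
16 | racemic acylketene from 15 | O=C=CC(=O)C(c1cc(Br)cc(OCc2ccccc2)c1OCc1ccccc1)c1cc(=O)cc(-c2ccc(OCc3ccccc3)cc2)o1 | intermediate
17 | dienylketene, enol isomer with the ketene arm cis to the pyranone | O=C=C/C(O)=C(/c1cc(Br)cc(OCc2ccccc2)c1OCc1ccccc1)c1cc(=O)cc(-c2ccc(OCc3ccccc3)cc2)o1 | intermediate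
18 | racemic cyclohexadienone, primary electrocyclisation product (H on C4a'') | O=C1C=C(O)C(c3cc(Br)cc(OCc4ccccc4)c3OCc3ccccc3)=C2OC(c3ccc(OCc4ccccc4)cc3)=CC(=O)C12 | intermediate
19 | 8-[2,3-bis(benzyloxy)-5-bromophenyl]-2-[4-(benzyloxy)phenyl]-5,7-dihydroxy-4H-chromen-4-one | Oc1cc(O)c2c(=O)cc(-c3ccc(OCc4ccccc4)cc3)oc2c1-c1cc(Br)cc(OCc2ccccc2)c1OCc1ccccc1 | intermediate
20 | 5,7-bis(benzyloxy)-8-[2,3-bis(benzyloxy)-5-bromophenyl]-2-[4-(benzyloxy)phenyl]-4H-chromen-4-one | O=c1cc(-c2ccc(OCc3ccccc3)cc2)oc2c(-c3cc(Br)cc(OCc4ccccc4)c3OCc3ccccc3)c(OCc3ccccc3)cc(OCc3ccccc3)c12 | intermediate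
21 | pinacol boronate of 20 | O=c1cc(-c2ccc(OCc3ccccc3)cc2)oc2c(-c3cc(B4OC(C)(C)C(C)(C)O4)cc(OCc4ccccc4)c3OCc3ccccc3)c(OCc3ccccc3)cc(OCc3ccccc3)c12 | intermediate
22 | {3,4-bis(benzyloxy)-5-[5,7-bis(benzyloxy)-2-(4-benzyloxyphenyl)-4-oxo-4H-chromen-8-yl]phenyl}boronic acid | O=c1cc(-c2ccc(OCc3ccccc3)cc2)oc2c(-c3cc(B(O)O)cc(OCc4ccccc4)c3OCc3ccccc3)c(OCc3ccccc3)cc(OCc3ccccc3)c12 | intermediate
23 | 5,7-dihydroxychromone | O=c1ccoc2cc(O)cc(O)c12 | starting material
24 | 5,7-bis(benzyloxy)-4H-chromen-4-one | O=c1ccoc2cc(OCc3ccccc3)cc(OCc3ccccc3)c12 | intermediate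
25 | (2S)-heptabenzyl ether of the target | O=C1C[C@@H](c2cc(OCc3ccccc3)c(OCc3ccccc3)c(-c3c(OCc4ccccc4)cc(OCc4ccccc4)c4c(=O)cc(-c5ccc(OCc6ccccc6)cc5)oc34)c2)Oc2cc(OCc3ccccc3)cc(OCc3ccccc3)c21 | intermediate
26 | (2S)-2-{3,4-dihydroxy-5-[5,7-dihydroxy-2-(4-hydroxyphenyl)-4-oxo-4H-chromen-8-yl]phenyl}-5,7-dihydroxy-2,3-dihydro-4H-chromen-4-one | O=C1C[C@@H](c2cc(O)c(O)c(-c3c(O)cc(O)c4c(=O)cc(-c5ccc(O)cc5)oc34)c2)Oc2cc(O)cc(O)c21 | target

**Step count**

- Total steps: 16.
- Longest linear sequence: 14 (steps 1–4, 6–13, 15, 16).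

**Steps most likely to fail**

**Step 10.**
- *Risk.* The acylketene may be drained by dimerisation or by ring closure onto C6' of ring B. Alternatively, the tert-butyl ester may fragment to isobutene and CO2 before the ketene forms.
- *Fallback (known chemistry, sets out from 3, returns at 20).* The biaryl bond is made by cross-coupling instead of by ring construction. Aldehyde 3 is oxidised (NaClO2, NaH2PO4, 2-methyl-2-butene) to 2,3-bis(benzyloxy)-5-bromobenzoic acid F1. Decarboxylative iodination (I2, K3PO4, MeCN, 100 °C) then gives 1,2-bis(benzyloxy)-5-bromo-3-iodobenzene F2. Selective iodine–magnesium exchange (iPrMgCl·LiCl, THF, −30 °C), B(OMe)3 and aqueous acid give [2,3-bis(benzyloxy)-5-bromophenyl]boronic acid F3. In parallel, commercial apigenin is perbenzylated (BnBr, K2CO3, DMF) to 5,7-bis(benzyloxy)-2-[4-(benzyloxy)phenyl]-4H-chromen-4-one F4. Iodination at C8'' (N-iodosuccinimide, CF3CO2H, MeCN) gives the 8-iodoflavone F5. Suzuki–Miyaura coupling of F3 with F5 [Pd(PPh3)4, Na2CO3, DME/H2O, 80 °C], in which the aryl iodide reacts ahead of the aryl bromide, gives 20.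

**Step 9.**
- *Risk.* Acid 12 may lose CO2 during activation, or the imidazolide may enolise completely so that the malonate never adds.
- *Fallback (sets out from 10, returns at 15).* The free acid is avoided and the chain is built by forming C6''–C5'' instead of C7''–C6''. Dienolate 11 is acetylated with N-methoxy-N-methylacetamide [LiN(SiMe3)2, THF, −78 to 0 °C] to racemic 1-[2,3-bis(benzyloxy)-5-bromophenyl]-1-{6-[4-(benzyloxy)phenyl]-4-oxo-4H-pyran-2-yl}propan-2-one F6. LiN(iPr)2 (3 equiv, THF, −78 °C) converts F6 into its dianion. The terminal CH2 carbanion, the more reactive site, is tert-butoxycarbonylated with di-tert-butyl dicarbonate to give 15.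

**Step 15.**
- *Risk.* Insertion into the electron-rich acceptor may be slow, letting protodeboronation of the valuable boronic acid win. Facial selectivity may also be poor because of the 5-benzyloxy group next to the carbonyl.
- *Fallback (sets out from 20, returns at 25).* Ring C is closed from a chalcone and the enantiomers are separated. Palladium-catalysed formylation of 20 [Pd(OAc)2, di(1-adamantyl)-n-butylphosphine, CO/H2, TMEDA, toluene, 100 °C] gives 3,4-bis(benzyloxy)-5-[5,7-bis(benzyloxy)-2-(4-benzyloxyphenyl)-4-oxo-4H-chromen-8-yl]benzaldehyde F7. Claisen–Schmidt condensation with purchased 1-[2,4-bis(benzyloxy)-6-hydroxyphenyl]ethanone (KOH, EtOH/THF, rt) gives the (E)-2'-hydroxychalcone F8. Oxa-Michael cyclisation (NaOAc, EtOH, reflux) gives the racemic heptabenzyl flavanone F9. Preparative chromatography on a chiral stationary phase then gives the (2S)-enantiomer 25.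

**Further compounds**

F1 | step 10 | 2,3-bis(benzyloxy)-5-bromobenzoic acid | OC(=O)c1cc(Br)cc(OCc2ccccc2)c1OCc1ccccc1
F2 | step 10 | 1,2-bis(benzyloxy)-5-bromo-3-iodobenzene | Ic1cc(Br)cc(OCc2ccccc2)c1OCc1ccccc1
F3 | step 10 | [2,3-bis(benzyloxy)-5-bromophenyl]boronic acid | OB(O)c1cc(Br)cc(OCc2ccccc2)c1OCc1ccccc1
F4 | step 10 | 5,7-bis(benzyloxy)-2-[4-(benzyloxy)phenyl]-4H-chromen-4-one | O=c1cc(-c2ccc(OCc3ccccc3)cc2)oc2cc(OCc3ccccc3)cc(OCc3ccccc3)c12
F5 | step 10 | 5,7-bis(benzyloxy)-2-[4-(benzyloxy)phenyl]-8-iodo-4H-chromen-4-one | O=c1cc(-c2ccc(OCc3ccccc3)cc2)oc2c(I)c(OCc3ccccc3)cc(OCc3ccccc3)c12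
F6 | step 9 | racemic 1-[2,3-bis(benzyloxy)-5-bromophenyl]-1-{6-[4-(benzyloxy)phenyl]-4-oxo-4H-pyran-2-yl}propan-2-one | CC(=O)C(c1cc(Br)cc(OCc2ccccc2)c1OCc1ccccc1)c1cc(=O)cc(-c2ccc(OCc3ccccc3)cc2)o1
F7 | step 15 | 3,4-bis(benzyloxy)-5-[5,7-bis(benzyloxy)-2-(4-benzyloxyphenyl)-4-oxo-4H-chromen-8-yl]benzaldehyde | O=Cc1cc(OCc2ccccc2)c(OCc2ccccc2)c(-c2c(OCc3ccccc3)cc(OCc3ccccc3)c3c(=O)cc(-c4ccc(OCc5ccccc5)cc4)oc23)c1
F8 | step 15 | (E)-1-[2,4-bis(benzyloxy)-6-hydroxyphenyl]-3-{3,4-bis(benzyloxy)-5-[5,7-bis(benzyloxy)-2-(4-benzyloxyphenyl)-4-oxo-4H-chromen-8-yl]phenyl}prop-2-en-1-one | O=C(/C=C/c1cc(OCc2ccccc2)c(OCc2ccccc2)c(-c2c(OCc3ccccc3)cc(OCc3ccccc3)c3c(=O)cc(-c4ccc(OCc5ccccc5)cc4)oc23)c1)c1c(O)cc(OCc2ccccc2)cc1OCc1ccccc1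
F9 | step 15 | racemic heptabenzyl flavanone (racemate of 25) | O=C1CC(c2cc(OCc3ccccc3)c(OCc3ccccc3)c(-c3c(OCc4ccccc4)cc(OCc4ccccc4)c4c(=O)cc(-c5ccc(OCc6ccccc6)cc5)oc34)c2)Oc2cc(OCc3ccccc3)cc(OCc3ccccc3)c21
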